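**Retrosynthetic overview**
- Both aryl ester bonds are cut at the phenol oxygens of rings A and B, and each acyl ring (B, then C) is traced back past its aromatic stage to an open-chain aryl 3,5,7-trioxooctanoate, that is, to a phenol plus a 3,5-dioxohexanoyl ketene.
- The strategy rests on this feature: rings B and C are each a 2,4-dioxygenated 6-methylbenzoyl unit whose C1 carbonyl carbon is bonded to an aryl oxygen. O-H addition of a phenol to the ketene, then a C2 to C7 aldol and loss of water, gives exactly this pattern.
- One diketo-dioxinone, made from trimethyldioxinone by two C-acylations, serves as the ketene source for both rings.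
- Ring order: ring A is bought (methyl orsellinate, 2-OH masked as benzyl ether). Ring B is grown on the ring A 4-oxygen, differentiated (4-OBn, 2-OMe) and debenzylated. Ring C is grown on the ring B 4-oxygen, and its 4-OH is methylated last.

Key step: step 10

Remark: the dioxinone, acetyl chloride, the Weinreb amide and methyl orsellinate are taken as purchased; the target has no stereo element, and the cyclic aldol adducts are transient racemic mixtures whose stereocentres disappear on aromatization. Acylketene 10 arises from 5 in both annulations; it is entered as an unisolated intermediate at step 6, where it first forms, and step 10 refers back to it.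

**Route**

Step 1
Reactants: 1 2,2,6-trimethyl-4H-1,3-dioxin-4-one; 2 acetyl chloride
Product: 3 2,2-dimethyl-6-(2-oxopropyl)-4H-1,3-dioxin-4-one (keto-dioxinone)
Conditions: 1 (2 equiv), LiN(SiMe3)2 (2 equiv), THF, −78 °C; then 2 (1 equiv), −78 → 0 °C; aq. NH4Cl
Reagents that add atoms: none
Why: Kinetic deprotonation of the 6-methyl group gives the lithium dienolate, which is acylated at its terminal carbon by acetyl chloride in a vinylogous Claisen-type C-acylation, the second equivalent of dienolate taking up the more acidic proton of the product.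

Step 2
Reactants: 3 keto-dioxinone; 4 N-methoxy-N-methylacetamide
Product: 5 6-(2,4-dioxopentyl)-2,2-dimethyl-4H-1,3-dioxin-4-one (diketo-dioxinone, prepared in quantity for steps 6 and 10)
Conditions: LiN(iPr)2 (2.2 equiv), THF, −78 °C; then 4, −78 → −30 °C; 1 M aq. HCl quench
Reagents that add atoms: none
Why: Two equivalents of amide base form the dianion, whose more reactive terminal carbanion adds to the Weinreb amide to give a chelated tetrahedral adduct that collapses only on work-up, so over-addition is avoided (dianion Claisen-type acylation).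

Step 3
Reactants: 6 methyl 2,4-dihydroxy-6-methylbenzoate (methyl orsellinate, ring A)
Product: 7 methyl 2-hydroxy-4-(methoxymethoxy)-6-methylbenzoate
Conditions: MOMCl (1.1 equiv), iPr2NEt, CH2Cl2, 0 °C → rt
Reagents that add atoms: chloromethyl methyl ether, COCCl
Why: The 2-OH is held in a hydrogen bond to the ester carbonyl and is less nucleophilic, so one equivalent of MOMCl etherifies only the 4-OH (selective O-alkylation); the acetal is chosen over a silyl ether because it survives the carbonate benzylation that follows.

Step 4
Reactants: 7 methyl 2-hydroxy-4-(methoxymethoxy)-6-methylbenzoate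
Product: 8 methyl 2-(benzyloxy)-4-(methoxymethoxy)-6-methylbenzoate
Conditions: BnBr, K2CO3, DMF, 60 °C
Reagents that add atoms: benzyl bromide, BrCc1ccccc1
Why: Carbonate in warm DMF deprotonates the chelated phenol and the phenoxide is benzylated by SN2 displacement (Williamson ether synthesis), the MOM acetal being stable to base.

Step 5
Reactants: 8 methyl 2-(benzyloxy)-4-(methoxymethoxy)-6-methylbenzoate
Product: 9 methyl 2-(benzyloxy)-4-hydroxy-6-methylbenzoate
Conditions: HCl (cat.), MeOH, 45 °C
Reagents that add atoms: none
Why: Acid-catalysed acetal exchange with methanol removes the MOM group as dimethoxymethane, while the benzyl ether and the methyl ester (in methanol) are untouched.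

Step 6
Reactants: 5 diketo-dioxinone; 9 methyl 2-(benzyloxy)-4-hydroxy-6-methylbenzoate
Product: 13 3-(benzyloxy)-4-(methoxycarbonyl)-5-methylphenyl 2,4-dihydroxy-6-methylbenzoate (didepside, ring B as free diol), via acylketene 10 (not isolated), via aryl trioxooctanoate 11 (not isolated), via aldol adduct 12 (not isolated)
Conditions: 5 (1.5 equiv, slow addition) to 9 in PhMe, 110 °C; cool to rt, Et3N (1 equiv); then HCl (4 M in 1,4-dioxane, 3 equiv), rt
Reagents that add atoms: none
Why: Proposed new method: retro-hetero-Diels-Alder loss of acetone from 5 gives acylketene 10, the only free phenol of 9 adds to it to give aryl ester 11, and an Et3N-mediated 6-(enolendo)-exo-trig aldol of C2 onto the C7 ketone followed by acid dehydration of 12 aromatizes ring B; the closest known reaction type is the diketo-dioxinone thermolysis, alcohol capture and aldol aromatization to alkyl resorcylates, extended here to a phenol as the trap.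

Step 7
Reactants: 13 didepside with ring B as free diol
Product: 14 3-(benzyloxy)-4-(methoxycarbonyl)-5-methylphenyl 4-(benzyloxy)-2-hydroxy-6-methylbenzoate
Conditions: BnBr (1.05 equiv), K2CO3 (1.1 equiv), acetone, rt → 40 °C
Reagents that add atoms: benzyl bromide, BrCc1ccccc1
Why: The ring B 4-OH is not hydrogen-bonded and is the more acidic, so one equivalent of base and benzyl bromide should alkylate it alone (Williamson ether synthesis), the hindered depside ester being inert to carbonate in acetone.

Step 8
Reactants: 14 ring B 4-benzyl ether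
Product: 15 3-(benzyloxy)-4-(methoxycarbonyl)-5-methylphenyl 4-(benzyloxy)-2-methoxy-6-methylbenzoate
Conditions: MeI (3 equiv), K2CO3, DMF, 45 °C
Reagents that add atoms: iodomethane, CI
Why: With no other free hydroxyl left, the chelated ring B 2-OH is deprotonated in DMF and methylated by SN2 reaction with MeI (Williamson ether synthesis), the di-ortho-substituted aryl ester being shielded from attack.

Step 9
Reactants: 15 bis(benzyl) ether of the didepside
Product: 16 3-hydroxy-4-(methoxycarbonyl)-5-methylphenyl 4-hydroxy-2-methoxy-6-methylbenzoate (ring A 2-OH, ring B 2-OMe and 4-OH)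
Conditions: H2 (1 atm), 10% Pd/C, EtOAc, rt
Reagents that add atoms: none
Why: Catalytic hydrogenolysis cleaves both benzylic C-O bonds and leaves the aryl ester, the methyl ester and the methyl ether intact.

Step 10
Reactants: 5 diketo-dioxinone; 16 didepside phenol
Product: 19 4-{[3-hydroxy-4-(methoxycarbonyl)-5-methylphenoxy]carbonyl}-3-methoxy-5-methylphenyl 2,4-dihydroxy-6-methylbenzoate (tridepside, ring C as free diol), via aryl trioxooctanoate 17 (not isolated), via aldol adduct 18 (not isolated)
Conditions: 5 (1.5 equiv, slow addition) to 16 in PhMe, 110 °C; cool to rt, Et3N (1 equiv); then HCl (4 M in 1,4-dioxane, 3 equiv), rt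
Reagents that add atoms: none
Why: Proposed new method: heating 5 again expels acetone by a retro-hetero-Diels-Alder reaction and regenerates acylketene 10, the same transient species as in step 6, whose ketene carbon is captured by the ring B 4-OH of 16, so the aryl ester C-O bond of 17 forms while that acyl carbon is still unhindered. Et3N then enolizes the C2 methylene between the ester and the C3 ketone, this carbon adds to the C7 methyl ketone to give 18, and acid dehydration with tautomerization delivers benzene ring C carrying its 2-OH, 4-OH and 6-methyl. The closest known reaction type is the thermolysis of diketo-dioxinones with capture by an alcohol and aldol aromatization to alkyl resorcylates, together with the capture of simple acylketenes by phenols to give aryl acetoacetates; new here are the phenol as trap for the triketo chain and the survival of the aryl ester through the aldol stage. Ring C closes by a 6-(enolendo)-exo-trig aldol that forms the C2-C7 bond, and the two stereocentres of 18 vanish on aromatization, so none has to be controlled. Two selectivities are needed: the free para phenol of ring B must react ahead of the ring A 2-OH, which the hydrogen bond of the latter to its ortho ester carbonyl and its crowding should secure, and the C-aldol must outrun lactonization of the C5 enol onto the aryl ester with loss of the phenoxide, which is addressed by an amine base in an aprotic medium free of alkoxide and by acid for the dehydration.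

Step 11
Reactants: 19 tridepside with ring C as free diol
Product: 20 4-{[3-hydroxy-4-(methoxycarbonyl)-5-methylphenoxy]carbonyl}-3-methoxy-5-methylphenyl 2-hydroxy-4-methoxy-6-methylbenzoate (target CNP0357736.0)
Conditions: MeI (1.05 equiv), K2CO3 (1.0 equiv), acetone, rt
Reagents that add atoms: iodomethane, CI
Why: The ring C 4-OH is the only hydroxyl not hydrogen-bonded to an ortho ester carbonyl and is the most acidic, so one equivalent of carbonate and MeI should methylate it alone at room temperature (selective Williamson ether synthesis).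

**Compound list**
1 | 2,2,6-trimethyl-4H-1,3-dioxin-4-one | CC1=CC(=O)OC(C)(C)O1 | starting material
2 | acetyl chloride | CC(=O)Cl | starting material
3 | 2,2-dimethyl-6-(2-oxopropyl)-4H-1,3-dioxin-4-one | CC(=O)CC1=CC(=O)OC(C)(C)O1 | intermediate
4 | N-methoxy-N-methylacetamide | CON(C)C(C)=O | starting material
5 | 6-(2,4-dioxopentyl)-2,2-dimethyl-4H-1,3-dioxin-4-one | CC(=O)CC(=O)CC1=CC(=O)OC(C)(C)O1 | intermediate
6 | methyl 2,4-dihydroxy-6-methylbenzoate (methyl orsellinate) | COC(=O)c1c(C)cc(O)cc1O | starting material
7 | methyl 2-hydroxy-4-(methoxymethoxy)-6-methylbenzoate | COCOc1cc(C)c(C(=O)OC)c(O)c1 | intermediate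
8 | methyl 2-(benzyloxy)-4-(methoxymethoxy)-6-methylbenzoate | COCOc1cc(C)c(C(=O)OC)c(OCc2ccccc2)c1 | intermediate
9 | methyl 2-(benzyloxy)-4-hydroxy-6-methylbenzoate | COC(=O)c1c(C)cc(O)cc1OCc1ccccc1 | intermediate
10 | 3,5,7-trioxooct-1-en-1-one (3,5-dioxohexanoyl ketene) | CC(=O)CC(=O)CC(=O)C=C=O | intermediate
11 | 3-(benzyloxy)-4-(methoxycarbonyl)-5-methylphenyl 3,5,7-trioxooctanoate | CC(=O)CC(=O)CC(=O)CC(=O)Oc1cc(C)c(C(=O)OC)c(OCc2ccccc2)c1 | intermediate
12 | 3-(benzyloxy)-4-(methoxycarbonyl)-5-methylphenyl 2-hydroxy-2-methyl-4,6-dioxocyclohexane-1-carboxylate (racemic, mixture of diastereomers and enol forms) | CC1(O)CC(=O)CC(=O)C1C(=O)Oc1cc(C)c(C(=O)OC)c(OCc2ccccc2)c1 | intermediate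
13 | 3-(benzyloxy)-4-(methoxycarbonyl)-5-methylphenyl 2,4-dihydroxy-6-methylbenzoate | COC(=O)c1c(C)cc(OC(=O)c2c(C)cc(O)cc2O)cc1OCc1ccccc1 | intermediate
14 | 3-(benzyloxy)-4-(methoxycarbonyl)-5-methylphenyl 4-(benzyloxy)-2-hydroxy-6-methylbenzoate | COC(=O)c1c(C)cc(OC(=O)c2c(C)cc(OCc3ccccc3)cc2O)cc1OCc1ccccc1 | intermediate
15 | 3-(benzyloxy)-4-(methoxycarbonyl)-5-methylphenyl 4-(benzyloxy)-2-methoxy-6-methylbenzoate | COC(=O)c1c(C)cc(OC(=O)c2c(C)cc(OCc3ccccc3)cc2OC)cc1OCc1ccccc1 | intermediate
16 | 3-hydroxy-4-(methoxycarbonyl)-5-methylphenyl 4-hydroxy-2-methoxy-6-methylbenzoate | COC(=O)c1c(C)cc(OC(=O)c2c(C)cc(O)cc2OC)cc1O | intermediate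
17 | 4-{[3-hydroxy-4-(methoxycarbonyl)-5-methylphenoxy]carbonyl}-3-methoxy-5-methylphenyl 3,5,7-trioxooctanoate | CC(=O)CC(=O)CC(=O)CC(=O)Oc1cc(C)c(C(=O)Oc2cc(C)c(C(=O)OC)c(O)c2)c(OC)c1 | intermediate
18 | 4-{[3-hydroxy-4-(methoxycarbonyl)-5-methylphenoxy]carbonyl}-3-methoxy-5-methylphenyl 2-hydroxy-2-methyl-4,6-dioxocyclohexane-1-carboxylate (racemic, mixture of diastereomers and enol forms) | CC1(O)CC(=O)CC(=O)C1C(=O)Oc1cc(C)c(C(=O)Oc2cc(C)c(C(=O)OC)c(O)c2)c(OC)c1 | intermediate
19 | 4-{[3-hydroxy-4-(methoxycarbonyl)-5-methylphenoxy]carbonyl}-3-methoxy-5-methylphenyl 2,4-dihydroxy-6-methylbenzoate | COC(=O)c1c(C)cc(OC(=O)c2c(C)cc(OC(=O)c3c(C)cc(O)cc3O)cc2OC)cc1O | intermediate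
20 | 4-{[3-hydroxy-4-(methoxycarbonyl)-5-methylphenoxy]carbonyl}-3-methoxy-5-methylphenyl 2-hydroxy-4-methoxy-6-methylbenzoate (CNP0357736.0) | COC(=O)c1c(C)cc(OC(=O)c2c(C)cc(OC(=O)c3c(C)cc(OC)cc3O)cc2OC)cc1O | target

**Step count**
Total steps: 11. Longest linear sequence: 9 steps (6 → 7 → 8 → 9 → 13 → 14 → 15 → 16 → 19 → 20, steps 3 to 11).

**Steps most likely to fail**

1. Step 10 (Proposed new method). What may go wrong:
- the C5 enol may lactonize onto the aryl ester during the base stage and expel the ring B phenoxide;
- the ketene may be captured by its own enol before the weakly nucleophilic phenol reaches it;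
- the chelated ring A hydroxyl may be acylated in competition.

Fallback, setting out from 6 and 16 and coming back at 19: methyl orsellinate 6 would be benzylated on both hydroxyls (BnBr, K2CO3, DMF, 60 °C) to methyl 2,4-bis(benzyloxy)-6-methylbenzoate F1. Saponification (KOH, aqueous DMSO, 90 °C) would give 2,4-bis(benzyloxy)-6-methylbenzoic acid F2. This acid would be activated as its mixed anhydride with trifluoroacetic anhydride in toluene at rt and should esterify the unchelated ring B phenol of 16 to the bis(benzyl) tridepside F3. Hydrogenolysis of F3 (H2, Pd/C, EtOAc) returns to 19.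

2. Step 6 (Proposed new method). What may go wrong: the same loss of the aryl ester by enol lactonization with phenoxide expulsion, and self-capture of the ketene ahead of the intermolecular phenol addition.

Fallback, setting out from 6 and 9 and coming back at 15: selective benzylation of the unchelated hydroxyl of 6 (BnBr 1 equiv, K2CO3, acetone, rt) would give methyl 4-(benzyloxy)-2-hydroxy-6-methylbenzoate F4. Methylation (MeI, K2CO3, DMF, 45 °C) would give methyl 4-(benzyloxy)-2-methoxy-6-methylbenzoate F5, and saponification (KOH, aqueous DMSO, 90 °C) 4-(benzyloxy)-2-methoxy-6-methylbenzoic acid F6. Esterification of phenol 9 with F6 through the mixed trifluoroacetic anhydride (TFAA, toluene, rt) should give 15 directly, so that steps 6 to 8 are bypassed.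

3. Step 11. What may go wrong: alkylation may run on to one of the chelated hydroxyls, or the phenoxide and carbonate may cleave or transfer a depside ester, on the most advanced material.

Fallback, setting out from 6 and 16 and coming back at 20: the methyl ether would be brought in with a preformed ring C acid. Selective methylation of 6 (MeI 1 equiv, K2CO3, acetone, rt) would give methyl 2-hydroxy-4-methoxy-6-methylbenzoate F7. Benzylation (BnBr, K2CO3, DMF, 60 °C) would give methyl 2-(benzyloxy)-4-methoxy-6-methylbenzoate F8, and saponification (KOH, aqueous DMSO, 90 °C) 2-(benzyloxy)-4-methoxy-6-methylbenzoic acid F9. Esterification of 16 with F9 (TFAA, toluene, rt) should give the ring C 2-benzyl ether of the target F10, and hydrogenolysis (H2, Pd/C, EtOAc) would give 20.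

**Further compounds**
F1 | step 10 | methyl 2,4-bis(benzyloxy)-6-methylbenzoate | COC(=O)c1c(C)cc(OCc2ccccc2)cc1OCc1ccccc1
F2 | step 10 | 2,4-bis(benzyloxy)-6-methylbenzoic acid | Cc1cc(OCc2ccccc2)cc(OCc2ccccc2)c1C(=O)O
F3 | step 10 | 4-{[3-hydroxy-4-(methoxycarbonyl)-5-methylphenoxy]carbonyl}-3-methoxy-5-methylphenyl 2,4-bis(benzyloxy)-6-methylbenzoate | COC(=O)c1c(C)cc(OC(=O)c2c(C)cc(OC(=O)c3c(C)cc(OCc4ccccc4)cc3OCc3ccccc3)cc2OC)cc1O
F4 | step 6 | methyl 4-(benzyloxy)-2-hydroxy-6-methylbenzoate | COC(=O)c1c(C)cc(OCc2ccccc2)cc1O
F5 | step 6 | methyl 4-(benzyloxy)-2-methoxy-6-methylbenzoate | COC(=O)c1c(C)cc(OCc2ccccc2)cc1OC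
F6 | step 6 | 4-(benzyloxy)-2-methoxy-6-methylbenzoic acid | COc1cc(OCc2ccccc2)cc(C)c1C(=O)O
F7 | step 11 | methyl 2-hydroxy-4-methoxy-6-methylbenzoate | COC(=O)c1c(C)cc(OC)cc1O
F8 | step 11 | methyl 2-(benzyloxy)-4-methoxy-6-methylbenzoate | COC(=O)c1c(C)cc(OC)cc1OCc1ccccc1
F9 | step 11 | 2-(benzyloxy)-4-methoxy-6-methylbenzoic acid | COc1cc(C)c(C(=O)O)c(OCc2ccccc2)c1
F10 | step 11 | 4-{[3-hydroxy-4-(methoxycarbonyl)-5-methylphenoxy]carbonyl}-3-methoxy-5-methylphenyl 2-(benzyloxy)-4-methoxy-6-methylbenzoate | COC(=O)c1c(C)cc(OC(=O)c2c(C)cc(OC(=O)c3c(C)cc(OC)cc3OCc3ccccc3)cc2OC)cc1O
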